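The route rests on cutting the C5–C10 bond of ring A, the bond between the tertiary C5 and the quaternary, methyl-bearing C10. It exploits that these neighbours carry the ring B arms C6 and C9. Tied as a lactone carbonyl (C6) and an allylic carbinol (C11, next to C9=C10), they give a ten-membered (E)-alkenyl lactone with a C4 malonate and a silyloxyethyl arm on C11. One Ireland–Claisen ring contraction of its silyl ketene acetal closes ring A, sets C10 by chirality transfer from C11 and C5 through the acetal geometry, and frees the C6 carboxyl and the (E)-C9=C11 alkene from which ring B is closed.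

Key step: step 8

Remark: labdane locants (C1–C20) are used throughout; the target is read as 8α-hydroxylabda-13(16),14-dien-19-yl (Z)-ferulate of the normal series (5α-H, 9α-H, 10β-CH3, 8β-CH3, 4α-CH3, axial 4β-CH2O); compounds 9 and 32 are taken as purchasable.

Step 1
Reactants: 1 5-chloropent-1-yne; 2 3-(tert-butyldimethylsilyloxy)propanal
Product: 4 rac-(E)-8-chloro-1-(tert-butyldimethylsilyloxy)-5-methyloct-4-en-3-ol, via alkenylalane 3 (not isolated)
Conditions: AlMe3, Cp2ZrCl2 (cat.), H2O (1 equiv), CH2Cl2, −20 °C; then 2, −78 °C to 0 °C; aq. potassium sodium tartrate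
Reagents that add atoms: trimethylaluminium, C[Al](C)C
Why: Zirconium-catalysed Negishi carboalumination adds CH3 and Al syn across the alkyne with CH3 on the internal carbon, which fixes the (E)-C9=C10 alkene, and the alkenylalane then adds 1,2 to the aldehyde (C11 is set later, in step 3).

Step 2
Reactants: 4 rac-(E)-8-chloro-1-(tert-butyldimethylsilyloxy)-5-methyloct-4-en-3-ol
Product: 5 (E)-8-chloro-1-(tert-butyldimethylsilyloxy)-5-methyloct-4-en-3-one
Conditions: activated MnO2, CH2Cl2, rt
Reagents that add atoms: none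
Why: MnO2 oxidation of an allylic alcohol should give the enone without touching the silyl ether, the chloride or the alkene geometry.

Step 3
Reactants: 5 (E)-8-chloro-1-(tert-butyldimethylsilyloxy)-5-methyloct-4-en-3-one
Product: 6 (3S,4E)-8-chloro-1-(tert-butyldimethylsilyloxy)-5-methyloct-4-en-3-ol
Conditions: (R)-2-methyl-CBS-oxazaborolidine (20 mol %), BH3·SMe2, THF, −30 °C; MeOH
Reagents that add atoms: none
Why: Corey–Bakshi–Shibata reduction, in which the ketone binds to the oxazaborolidine–borane complex with the alkenyl group as the large substituent, so the (R)-catalyst should deliver hydride to the face that gives (S)-C11.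

Step 4
Reactants: 6 (3S,4E)-8-chloro-1-(tert-butyldimethylsilyloxy)-5-methyloct-4-en-3-ol; 7 dimethyl malonate
Product: 8 dimethyl 2-[(4E,6S)-6-hydroxy-4-methyl-8-(tert-butyldimethylsilyloxy)oct-4-en-1-yl]malonate
Conditions: NaH, 7 (3 equiv), NaI (cat.), THF/DMF, 70 °C
Reagents that add atoms: none
Why: Malonic ester alkylation (SN2, iodide-assisted) at the primary chloride; with the malonate in excess over the base only the malonate is deprotonated, so the C11 hydroxyl stays free.

Step 5
Reactants: 8 dimethyl 2-[(4E,6S)-6-hydroxy-4-methyl-8-(tert-butyldimethylsilyloxy)oct-4-en-1-yl]malonate; 9 allyl bromoacetate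
Product: 10 dimethyl 2-[2-(allyloxy)-2-oxoethyl]-2-[(4E,6S)-6-hydroxy-4-methyl-8-(tert-butyldimethylsilyloxy)oct-4-en-1-yl]malonate
Conditions: NaH (1.0 equiv), THF, 0 °C; then 9, 0 °C to rt
Reagents that add atoms: none
Why: Second malonate alkylation with a reactive α-bromo ester makes the quaternary C4 and attaches C5–C6; the allyl ester is chosen because it can be removed under neutral conditions beside the silyl ether, the methyl esters and the allylic alcohol.

Step 6
Reactants: 10 dimethyl 2-[2-(allyloxy)-2-oxoethyl]-2-[(4E,6S)-6-hydroxy-4-methyl-8-(tert-butyldimethylsilyloxy)oct-4-en-1-yl]malonate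
Product: 11 (7E,9S)-9-hydroxy-3,3-bis(methoxycarbonyl)-7-methyl-11-(tert-butyldimethylsilyloxy)undec-7-enoic acid
Conditions: Pd(PPh3)4 (3 mol %), morpholine, THF, rt; aq. citric acid
Reagents that add atoms: none
Why: Tsuji–Trost deallylation, in which the π-allyl palladium complex formed from the allyl ester is captured by morpholine; the free allylic alcohol does not ionise under these conditions.

Step 7
Reactants: 11 (7E,9S)-9-hydroxy-3,3-bis(methoxycarbonyl)-7-methyl-11-(tert-butyldimethylsilyloxy)undec-7-enoic acid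
Product: 13 dimethyl (8E,10S)-10-[2-(tert-butyldimethylsilyloxy)ethyl]-8-methyl-2-oxooxacyclodec-8-ene-4,4-dicarboxylate, via mixed anhydride 12 (not isolated)
Conditions: 2,4,6-trichlorobenzoyl chloride, Et3N, THF, rt; slow addition to DMAP, toluene, 80 °C, high dilution
Reagents that add atoms: none
Why: Yamaguchi macrolactonisation, a standard closure for ten-membered lactones that carry an (E)-alkene next to the carbinol carbon; the C4 gem-diester should favour folded conformers, and C11 keeps its configuration because the alcohol acts as the nucleophile.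

Step 8
Reactants: 13 dimethyl (8E,10S)-10-[2-(tert-butyldimethylsilyloxy)ethyl]-8-methyl-2-oxooxacyclodec-8-ene-4,4-dicarboxylate
Product: 16 (1R,6R)-6-[(E)-4-(tert-butyldimethylsilyloxy)but-1-enyl]-2,2-bis(methoxycarbonyl)-6-methylcyclohexane-1-carboxylic acid, via silyl ketene acetal 14 (not isolated), via trimethylsilyl ester 15 (not isolated)
Conditions: LiN(iPr)2, TMSCl, THF/DMPU, −78 °C; then rt to 50 °C; aq. citric acid
Reagents that add atoms: none
Why: LiN(iPr)2 removes a C5 hydrogen (the only enolisable site, C4 being quaternary) and TMSCl traps the enolate as ketene acetal 14, which undergoes a concerted [3,3] shift in the array C5=C6–O–C11–C9=C10, forming C5–C10 as C11–O breaks and contracting the ten-membered ring to ring A. The closest known reaction type is the Ireland–Claisen ring contraction of alkenyl macrolactones, and its all-carbon counterpart is the Cope rearrangement of (E,E)-cyclodeca-1,5-dienes to trans-1,2-dialkenylcyclohexanes. Ring A closes transannularly between two trigonal carbons with both π bonds ending exocyclic (6-exo at C5 and at C10), through a chair in which the C1–C4 bridge is equatorial at both termini. C10 is controlled by C11: the C12 arm stays equatorial to avoid a 1,3-diaxial contact with the C20 methyl, so C5 bonds to the allyl face from which oxygen departs, which gives the (E)-C9=C11 alkene and the required C10 configuration from (S)-C11. C5 is controlled by the acetal geometry: with C4 anti to the ring oxygen (both π units trans in the ring) the chair places the C6 carboxyl trans to the C9 alkenyl arm and cis to C20, as the trans-decalin needs, whereas the acetal with C4 syn to the ring oxygen would give the C5 epimer through the same chair. The step therefore needs the anti acetal, which is expected from the s-trans lactone (C4 lies beside the carbonyl oxygen, so the outward C5 hydrogen leaves with least motion), from the dissociating co-solvent DMPU, which places the α-substituent of simple ester enolates next to the enolate oxygen, and from lithium bridging to a C4 ester carbonyl; the (E)-alkene fixed in step 1 keeps the chair open.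

Step 9
Reactants: 16 (1R,6R)-6-[(E)-4-(tert-butyldimethylsilyloxy)but-1-enyl]-2,2-bis(methoxycarbonyl)-6-methylcyclohexane-1-carboxylic acid
Product: 18 dimethyl (2R,3R)-3-[(E)-4-(tert-butyldimethylsilyloxy)but-1-enyl]-2-formyl-3-methylcyclohexane-1,1-dicarboxylate, via acid chloride 17 (not isolated)
Conditions: 1-chloro-N,N,2-trimethylprop-1-en-1-amine, CH2Cl2, 0 °C; then LiAlH(OtBu)3, THF, −78 °C
Reagents that add atoms: none
Why: Neutral acid chloride formation followed by LiAlH(OtBu)3 reduction should stop at the aldehyde, because this hindered hydride does not reduce methyl esters or the hindered aldehyde at −78 °C, and no base is present that could epimerise C5.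

Step 10
Reactants: 18 dimethyl (2R,3R)-3-[(E)-4-(tert-butyldimethylsilyloxy)but-1-enyl]-2-formyl-3-methylcyclohexane-1,1-dicarboxylate
Product: 19 dimethyl (2R,3R)-3-[(E)-4-(tert-butyldimethylsilyloxy)but-1-enyl]-3-methyl-2-[(E)-3-oxobut-1-enyl]cyclohexane-1,1-dicarboxylate
Conditions: Ph3P=CHC(O)CH3, toluene, 90 °C
Reagents that add atoms: 1-(triphenylphosphoranylidene)propan-2-one, CC(=O)C=P(c1ccccc1)(c1ccccc1)c1ccccc1
Why: Wittig olefination with a stabilised ylide adds C7, C8 and C17 as an (E)-enone under base-free conditions, so the C5 hydrogen next to the aldehyde is not at risk.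

Step 11
Reactants: 19 dimethyl (2R,3R)-3-[(E)-4-(tert-butyldimethylsilyloxy)but-1-enyl]-3-methyl-2-[(E)-3-oxobut-1-enyl]cyclohexane-1,1-dicarboxylate
Product: 20 dimethyl (2R,3R)-3-[(E)-4-(tert-butyldimethylsilyloxy)but-1-enyl]-3-methyl-2-(3-oxobutyl)cyclohexane-1,1-dicarboxylate
Conditions: Cu(OAc)2·H2O (5 mol %), 1,2-bis(diphenylphosphino)benzene (5 mol %), (HMe2Si)2O, t-BuOH, toluene, rt
Reagents that add atoms: none
Why: Catalytic CuH conjugate reduction (Stryker type) reduces only the enone C6=C7 bond and leaves the isolated C9=C11 alkene, the esters and the ketone carbonyl.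

Step 12
Reactants: 20 dimethyl (2R,3R)-3-[(E)-4-(tert-butyldimethylsilyloxy)but-1-enyl]-3-methyl-2-(3-oxobutyl)cyclohexane-1,1-dicarboxylate
Product: 21 dimethyl 13-(tert-butyldimethylsilyloxy)-8α-hydroxy-14,15,16-trinorlabdane-18,19-dioate
Conditions: SmI2 (2.5 equiv), HMPA, t-BuOH, THF, 0 °C to rt
Reagents that add atoms: none
Why: SmI2-promoted ketyl–olefin 6-exo-trig cyclisation, in which the C8 ketyl adds to C9 through a chair with the bulky O–Sm group and the C11 arm both equatorial (O–Sm away from the axial C20 methyl), which should give 8α-OH, 8β-CH3 and 9α-H; the C11 radical is then reduced and protonated by t-BuOH.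

Step 13
Reactants: 21 dimethyl 13-(tert-butyldimethylsilyloxy)-8α-hydroxy-14,15,16-trinorlabdane-18,19-dioate
Product: 22 methyl 13-(tert-butyldimethylsilyloxy)-8α-hydroxy-14,15,16,18-tetranorlabdan-19-oate (C4 epimers)
Conditions: NaCl, H2O, DMSO, 150 °C
Reagents that add atoms: none
Why: Krapcho dealkoxycarbonylation (chloride attack on an ester methyl, loss of CO2, protonation) removes one of the geminal esters; the C4 configuration does not matter because C4 is enolised in the next step.

Step 14
Reactants: 22 methyl 13-(tert-butyldimethylsilyloxy)-8α-hydroxy-14,15,16,18-tetranorlabdan-19-oate (C4 epimers)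
Product: 23 methyl 13-(tert-butyldimethylsilyloxy)-8α-hydroxy-14,15,16-trinorlabdan-19-oate
Conditions: LiN(iPr)2 (2.3 equiv), THF, −78 to −30 °C; MeI (1.2 equiv), −78 to −20 °C
Reagents that add atoms: iodomethane, CI
Why: Alkylation of the exocyclic C4 ester enolate of a trans-decalin, where MeI should enter along the equatorial α trajectory because the axial β one is blocked by the 1,3-diaxial C20 methyl, leaving the ester axial (C19) as in podocarpate-type resin acids; the hindered tertiary lithium alkoxide at C8 is not O-methylated at this temperature.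

Step 15
Reactants: 23 methyl 13-(tert-butyldimethylsilyloxy)-8α-hydroxy-14,15,16-trinorlabdan-19-oate
Product: 24 methyl 8α,13-dihydroxy-14,15,16-trinorlabdan-19-oate
Conditions: TBAF, THF, rt
Reagents that add atoms: none
Why: Fluoride cleavage of the primary silyl ether, which the hindered ester and the tertiary alcohol tolerate.

Step 16
Reactants: 24 methyl 8α,13-dihydroxy-14,15,16-trinorlabdan-19-oate
Product: 26 methyl 8α,13-epoxy-13-hydroxy-14,15,16-trinorlabdan-19-oate (lactol as both anomers), via hydroxy aldehyde 25 (not isolated)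
Conditions: (COCl)2, DMSO, CH2Cl2, −78 °C; Et3N, −78 to 0 °C
Reagents that add atoms: none
Why: Swern oxidation converts only the primary C13 alcohol (the tertiary C8 alcohol cannot be oxidised), and because the aldehyde is released only at low temperature, the six-membered lactol it forms with the 8α-hydroxyl is not oxidised further.

Step 17
Reactants: 26 methyl 8α,13-epoxy-13-hydroxy-14,15,16-trinorlabdan-19-oate (lactol as both anomers)
Product: 27 methyl 8α-hydroxy-15,16-dinorlabd-13-yn-19-oate
Conditions: dimethyl (1-diazo-2-oxopropyl)phosphonate, K2CO3, MeOH, rt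
Reagents that add atoms: dimethyl (1-diazo-2-oxopropyl)phosphonate, COP(=O)(OC)C(=[N+]=[N-])C(C)=O
Why: Ohira–Bestmann (Seyferth–Gilbert) homologation acts on the open hydroxy aldehyde 25 that is in equilibrium with the lactol, a known use of this reagent, and adds C14 as the terminal alkyne carbon.

Step 18
Reactants: 27 methyl 8α-hydroxy-15,16-dinorlabd-13-yn-19-oate
Product: 28 15,16-dinorlabd-13-yne-8α,19-diol
Conditions: LiAlH4, THF, 0 to 50 °C; Fieser work-up
Reagents that add atoms: none
Why: LiAlH4 reduction of the hindered axial ester to the C19 carbinol; an isolated terminal alkyne is not hydroaluminated under these conditions.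

Step 19
Reactants: 28 15,16-dinorlabd-13-yne-8α,19-diol
Product: 29 labda-13(16),14-diene-8α,19-diol
Conditions: ethylene (1 atm), second-generation Grubbs catalyst RuCl2(=CHPh)(H2IMes)(PCy3) (5 mol %), toluene, 60 °C
Reagents that add atoms: ethylene, C=C
Why: Ruthenium-carbene enyne cross-metathesis with ethylene turns the terminal alkyne into the 2-substituted buta-1,3-diene (C13=C16 and C14=C15) and tolerates free alcohols.

Step 20
Reactants: 29 labda-13(16),14-diene-8α,19-diol
Product: 30 8α-hydroxylabda-13(16),14-dien-19-yl bromoacetate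
Conditions: BrCH2COBr, pyridine, CH2Cl2, −20 °C
Reagents that add atoms: bromoacetyl bromide, BrCC(Br)=O
Why: Acylation with an acyl bromide should be selective for the primary C19 alcohol, since the tertiary C8 alcohol does not react at this temperature.

Step 21
Reactants: 30 8α-hydroxylabda-13(16),14-dien-19-yl bromoacetate
Product: 31 8α-hydroxylabda-13(16),14-dien-19-yl (diphenoxyphosphoryl)acetate
Conditions: (PhO)2P(O)H, Et3N, CH2Cl2, 0 °C to rt
Reagents that add atoms: diphenyl phosphite, O=[PH](Oc1ccccc1)Oc1ccccc1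
Why: Michaelis–Becker substitution of the α-bromo ester by the phosphite anion, the standard preparation of diaryl phosphonoacetates, builds the (Z)-selective olefination reagent on the hindered alcohol.

Step 22
Reactants: 31 8α-hydroxylabda-13(16),14-dien-19-yl (diphenoxyphosphoryl)acetate; 32 4-(tert-butyldimethylsilyloxy)-3-methoxybenzaldehyde
Product: 33 8α-hydroxylabda-13(16),14-dien-19-yl (Z)-3-[4-(tert-butyldimethylsilyloxy)-3-methoxyphenyl]prop-2-enoate
Conditions: NaH (1.05 equiv), THF, −78 °C; then 32, −78 to −20 °C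
Reagents that add atoms: none
Why: Ando-type Horner–Wadsworth–Emmons olefination, in which the electron-poor diaryl phosphonate makes oxaphosphetane collapse fast and irreversible, so the kinetic (Z)-cinnamate should predominate; any (E)-isomer is removed by chromatography.

Step 23
Reactants: 33 8α-hydroxylabda-13(16),14-dien-19-yl (Z)-3-[4-(tert-butyldimethylsilyloxy)-3-methoxyphenyl]prop-2-enoate
Product: 34 8α-hydroxylabda-13(16),14-dien-19-yl (Z)-3-(4-hydroxy-3-methoxyphenyl)prop-2-enoate (CNP0142252.2)
Conditions: TBAF, AcOH, THF, 0 °C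
Reagents that add atoms: none
Why: Buffered fluoride cleavage of the aryl silyl ether is fast at 0 °C and should leave the (Z)-enoate, the diene and the tertiary alcohol unchanged.

Compound list
1 | 5-chloropent-1-yne | ClCCCC#C | starting material
2 | 3-(tert-butyldimethylsilyloxy)propanal | CC(C)(C)[Si](C)(C)OCCC=O | starting material
3 | (E)-(5-chloro-2-methylpent-1-enyl)dimethylalane (not isolated) | ClCCC/C(C)=C/[Al](C)C | intermediate
4 | rac-(E)-8-chloro-1-(tert-butyldimethylsilyloxy)-5-methyloct-4-en-3-ol | OC(CCO[Si](C)(C)C(C)(C)C)/C=C(\C)CCCCl | intermediate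
5 | (E)-8-chloro-1-(tert-butyldimethylsilyloxy)-5-methyloct-4-en-3-one | O=C(CCO[Si](C)(C)C(C)(C)C)/C=C(\C)CCCCl | intermediate
6 | (3S,4E)-8-chloro-1-(tert-butyldimethylsilyloxy)-5-methyloct-4-en-3-ol | O[C@@H](CCO[Si](C)(C)C(C)(C)C)/C=C(\C)CCCCl | intermediate
7 | dimethyl malonate | COC(=O)CC(=O)OC | starting material
8 | dimethyl 2-[(4E,6S)-6-hydroxy-4-methyl-8-(tert-butyldimethylsilyloxy)oct-4-en-1-yl]malonate | O[C@@H](CCO[Si](C)(C)C(C)(C)C)/C=C(\C)CCCC(C(=O)OC)C(=O)OC | intermediate
9 | allyl bromoacetate | C=CCOC(=O)CBr | starting material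
10 | dimethyl 2-[2-(allyloxy)-2-oxoethyl]-2-[(4E,6S)-6-hydroxy-4-methyl-8-(tert-butyldimethylsilyloxy)oct-4-en-1-yl]malonate | O[C@@H](CCO[Si](C)(C)C(C)(C)C)/C=C(\C)CCCC(C(=O)OC)(C(=O)OC)CC(=O)OCC=C | intermediate
11 | (7E,9S)-9-hydroxy-3,3-bis(methoxycarbonyl)-7-methyl-11-(tert-butyldimethylsilyloxy)undec-7-enoic acid | O[C@@H](CCO[Si](C)(C)C(C)(C)C)/C=C(\C)CCCC(C(=O)OC)(C(=O)OC)CC(=O)O | intermediate
12 | 2,4,6-trichlorobenzoic mixed anhydride of 11 (not isolated) | O[C@@H](CCO[Si](C)(C)C(C)(C)C)/C=C(\C)CCCC(C(=O)OC)(C(=O)OC)CC(=O)OC(=O)c1c(Cl)cc(Cl)cc1Cl | intermediate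
13 | dimethyl (8E,10S)-10-[2-(tert-butyldimethylsilyloxy)ethyl]-8-methyl-2-oxooxacyclodec-8-ene-4,4-dicarboxylate (ring atoms O, C6, C5, C4, C3, C2, C1, C10, C9, C11) | O=C1O[C@@H](CCO[Si](C)(C)C(C)(C)C)/C=C(\C)CCCC(C(=O)OC)(C(=O)OC)C1 | intermediate
14 | trimethylsilyl ketene acetal of 13 (C5=C6, C4 anti to the ring oxygen; C9=C10 E; C11 S; not isolated) | C[Si](C)(C)O/C1=C\C(C(=O)OC)(C(=O)OC)CCC/C(C)=C/[C@H](CCO[Si](C)(C)C(C)(C)C)O1 | intermediate
15 | trimethylsilyl (1R,6R)-6-[(E)-4-(tert-butyldimethylsilyloxy)but-1-enyl]-2,2-bis(methoxycarbonyl)-6-methylcyclohexane-1-carboxylate (not isolated) | CC(C)(C)[Si](C)(C)OCC/C=C/[C@@]1(C)CCCC(C(=O)OC)(C(=O)OC)[C@@H]1C(=O)O[Si](C)(C)C | intermediate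
16 | (1R,6R)-6-[(E)-4-(tert-butyldimethylsilyloxy)but-1-enyl]-2,2-bis(methoxycarbonyl)-6-methylcyclohexane-1-carboxylic acid (C5 carboxyl trans to the C10 alkenyl arm, cis to the C10 methyl) | CC(C)(C)[Si](C)(C)OCC/C=C/[C@@]1(C)CCCC(C(=O)OC)(C(=O)OC)[C@@H]1C(=O)O | intermediate
17 | (1R,6R)-6-[(E)-4-(tert-butyldimethylsilyloxy)but-1-enyl]-2,2-bis(methoxycarbonyl)-6-methylcyclohexane-1-carbonyl chloride (not isolated) | CC(C)(C)[Si](C)(C)OCC/C=C/[C@@]1(C)CCCC(C(=O)OC)(C(=O)OC)[C@@H]1C(Cl)=O | intermediate
18 | dimethyl (2R,3R)-3-[(E)-4-(tert-butyldimethylsilyloxy)but-1-enyl]-2-formyl-3-methylcyclohexane-1,1-dicarboxylate | CC(C)(C)[Si](C)(C)OCC/C=C/[C@@]1(C)CCCC(C(=O)OC)(C(=O)OC)[C@@H]1C=O | intermediate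
19 | dimethyl (2R,3R)-3-[(E)-4-(tert-butyldimethylsilyloxy)but-1-enyl]-3-methyl-2-[(E)-3-oxobut-1-enyl]cyclohexane-1,1-dicarboxylate | CC(C)(C)[Si](C)(C)OCC/C=C/[C@@]1(C)CCCC(C(=O)OC)(C(=O)OC)[C@@H]1/C=C/C(C)=O | intermediate
20 | dimethyl (2R,3R)-3-[(E)-4-(tert-butyldimethylsilyloxy)but-1-enyl]-3-methyl-2-(3-oxobutyl)cyclohexane-1,1-dicarboxylate | CC(C)(C)[Si](C)(C)OCC/C=C/[C@@]1(C)CCCC(C(=O)OC)(C(=O)OC)[C@@H]1CCC(C)=O | intermediate
21 | dimethyl 13-(tert-butyldimethylsilyloxy)-8α-hydroxy-14,15,16-trinorlabdane-18,19-dioate (5α-H, 9α-H, 10β-CH3, 8β-CH3) | CC(C)(C)[Si](C)(C)OCCC[C@@H]1[C@@]2(C)CCCC(C(=O)OC)(C(=O)OC)[C@@H]2CC[C@@]1(C)O | intermediate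
22 | methyl 13-(tert-butyldimethylsilyloxy)-8α-hydroxy-14,15,16,18-tetranorlabdan-19-oate (C4 epimers) | CC(C)(C)[Si](C)(C)OCCC[C@@H]1[C@@]2(C)CCCC(C(=O)OC)[C@@H]2CC[C@@]1(C)O | intermediate
23 | methyl 13-(tert-butyldimethylsilyloxy)-8α-hydroxy-14,15,16-trinorlabdan-19-oate (4α-CH3, axial 4β-CO2CH3) | CC(C)(C)[Si](C)(C)OCCC[C@@H]1[C@@]2(C)CCC[C@](C)(C(=O)OC)[C@@H]2CC[C@@]1(C)O | intermediate
24 | methyl 8α,13-dihydroxy-14,15,16-trinorlabdan-19-oate | OCCC[C@@H]1[C@@]2(C)CCC[C@](C)(C(=O)OC)[C@@H]2CC[C@@]1(C)O | intermediate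
25 | methyl 8α-hydroxy-13-oxo-14,15,16-trinorlabdan-19-oate (open hydroxy aldehyde, not isolated) | O=CCC[C@@H]1[C@@]2(C)CCC[C@](C)(C(=O)OC)[C@@H]2CC[C@@]1(C)O | intermediate
26 | methyl 8α,13-epoxy-13-hydroxy-14,15,16-trinorlabdan-19-oate (lactol, both anomers) | OC3CC[C@@H]1[C@@]2(C)CCC[C@](C)(C(=O)OC)[C@@H]2CC[C@@]1(C)O3 | intermediate
27 | methyl 8α-hydroxy-15,16-dinorlabd-13-yn-19-oate | C#CCC[C@@H]1[C@@]2(C)CCC[C@](C)(C(=O)OC)[C@@H]2CC[C@@]1(C)O | intermediate
28 | 15,16-dinorlabd-13-yne-8α,19-diol | C#CCC[C@@H]1[C@@]2(C)CCC[C@](C)(CO)[C@@H]2CC[C@@]1(C)O | intermediate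
29 | labda-13(16),14-diene-8α,19-diol | C=CC(=C)CC[C@@H]1[C@@]2(C)CCC[C@](C)(CO)[C@@H]2CC[C@@]1(C)O | intermediate
30 | 8α-hydroxylabda-13(16),14-dien-19-yl bromoacetate | C=CC(=C)CC[C@@H]1[C@@]2(C)CCC[C@](C)(COC(=O)CBr)[C@@H]2CC[C@@]1(C)O | intermediate
31 | 8α-hydroxylabda-13(16),14-dien-19-yl (diphenoxyphosphoryl)acetate | C=CC(=C)CC[C@@H]1[C@@]2(C)CCC[C@](C)(COC(=O)CP(=O)(Oc3ccccc3)Oc3ccccc3)[C@@H]2CC[C@@]1(C)O | intermediate
32 | 4-(tert-butyldimethylsilyloxy)-3-methoxybenzaldehyde | COc1cc(C=O)ccc1O[Si](C)(C)C(C)(C)C | starting material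
33 | 8α-hydroxylabda-13(16),14-dien-19-yl (Z)-3-[4-(tert-butyldimethylsilyloxy)-3-methoxyphenyl]prop-2-enoate | C=CC(=C)CC[C@@H]1[C@@]2(C)CCC[C@](C)(COC(=O)/C=C\c3ccc(O[Si](C)(C)C(C)(C)C)c(OC)c3)[C@@H]2CC[C@@]1(C)O | intermediate
34 | 8α-hydroxylabda-13(16),14-dien-19-yl (Z)-3-(4-hydroxy-3-methoxyphenyl)prop-2-enoate (CNP0142252.2) | C=CC(=C)CC[C@@H]1[C@@]2(C)CCC[C@](C)(COC(=O)/C=C\c3ccc(O)c(OC)c3)[C@@H]2CC[C@@]1(C)O | target

Total step count: 23
Longest linear sequence: 23 steps (1 to 34)

Steps most likely to fail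

Step 8. The enolisation may place C4 syn to the ring oxygen, or give both acetal geometries, and the same chair then delivers the C5 epimer; the lactone enolate may also fragment before it is silylated. The fallback forms C5–C10 in an open-chain Ireland–Claisen rearrangement, where solvent control of ester enolate geometry is dependable, and closes ring A afterwards by alkylation. It sets out from alcohol 6 and comes back at acid 16. Trimethyl methanetricarboxylate is alkylated with tert-butyl bromoacetate (NaH, DMF) to 1-tert-butyl 2,2,2-trimethyl ethane-1,2,2,2-tetracarboxylate F1, and CF3CO2H gives 3,3,3-tris(methoxycarbonyl)propanoic acid F2. Esterification of 6 with F2 (dicyclohexylcarbodiimide, DMAP) gives the (3S,4E)-8-chloro-5-methyl-1-(tert-butyldimethylsilyloxy)oct-4-en-3-yl ester F3, whose only acidic hydrogens are at C5. LiN(iPr)2 in THF/DMPU, then TMSCl, should give the silyl ketene acetal F4 with the tricarboxymethyl group anti to the allyloxy oxygen. Its chair rearrangement (C12 arm equatorial) gives the trimethylsilyl ester F5 and, after work-up, the open-chain acid F6 with the C5 and C10 configurations of 16. NaOMe in MeOH/THF with NaI then removes one methoxycarbonyl group; the malonate anion so released displaces the C3 chloride (6-exo-tet) and closes ring A to 16.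

Step 12. The ketyl may be reduced to the secondary alcohol before it adds to C9, which is hindered by the neighbouring quaternary C10, or it may add with poor facial selectivity. The fallback replaces the radical closure by a polar one, sets out from ketone 20 and comes back at decalin 21. MeAlCl2 in CH2Cl2 at −78 °C should promote an intramolecular carbonyl–ene (Prins-type) reaction in which C9 attacks the complexed ketone and a C12 hydrogen passes to oxygen. A chair with the aluminium-bound oxygen equatorial (as in the citronellal-to-isopulegol closure) would give dimethyl (11E)-13-(tert-butyldimethylsilyloxy)-8α-hydroxy-14,15,16-trinorlabd-11-ene-18,19-dioate F7. Hydrogenation (H2, palladium on carbon, EtOAc) then gives 21.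

Step 7. Intermolecular esterification to diolides and oligomers may outrun closure of the strained ten-membered ring, and the hindered acid may direct acyl transfer to the aroyl carbonyl of the mixed anhydride. The fallback closes the ring by C–C bond formation at C4–C5 instead of lactonisation, sets out from hydroxy malonate 8 and comes back at lactone 13. Acylation of 8 with bromoacetyl bromide and pyridine gives the (S)-bromoacetate F8. Slow addition of F8 to Cs2CO3 in MeCN at 50 °C under high dilution should then close the ring by intramolecular malonate alkylation.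

Further compounds
F1 | step 8 | 1-tert-butyl 2,2,2-trimethyl ethane-1,2,2,2-tetracarboxylate | CC(C)(C)OC(=O)CC(C(=O)OC)(C(=O)OC)C(=O)OC
F2 | step 8 | 3,3,3-tris(methoxycarbonyl)propanoic acid | OC(=O)CC(C(=O)OC)(C(=O)OC)C(=O)OC
F3 | step 8 | (3S,4E)-8-chloro-5-methyl-1-(tert-butyldimethylsilyloxy)oct-4-en-3-yl 3,3,3-tris(methoxycarbonyl)propanoate | COC(=O)C(CC(=O)O[C@@H](CCO[Si](C)(C)C(C)(C)C)/C=C(\C)CCCCl)(C(=O)OC)C(=O)OC
F4 | step 8 | trimethylsilyl ketene acetal of F3 (tricarboxymethyl group anti to the allyloxy oxygen) | C[Si](C)(C)O/C(O[C@@H](CCO[Si](C)(C)C(C)(C)C)/C=C(\C)CCCCl)=C\C(C(=O)OC)(C(=O)OC)C(=O)OC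
F5 | step 8 | trimethylsilyl ester of F6 | CC(C)(C)[Si](C)(C)OCC/C=C/[C@@](C)(CCCCl)[C@@H](C(=O)O[Si](C)(C)C)C(C(=O)OC)(C(=O)OC)C(=O)OC
F6 | step 8 | open-chain acid: (E)-3-(3-chloropropyl)-3-methyl-2-[tris(methoxycarbonyl)methyl]-7-(tert-butyldimethylsilyloxy)hept-4-enoic acid with C5 and C10 as in 16 | CC(C)(C)[Si](C)(C)OCC/C=C/[C@@](C)(CCCCl)[C@@H](C(=O)O)C(C(=O)OC)(C(=O)OC)C(=O)OC
F7 | step 12 | dimethyl (11E)-13-(tert-butyldimethylsilyloxy)-8α-hydroxy-14,15,16-trinorlabd-11-ene-18,19-dioate | CC(C)(C)[Si](C)(C)OC/C=C/[C@@H]1[C@@]2(C)CCCC(C(=O)OC)(C(=O)OC)[C@@H]2CC[C@@]1(C)O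
F8 | step 7 | dimethyl 2-[(4E,6S)-6-(bromoacetoxy)-4-methyl-8-(tert-butyldimethylsilyloxy)oct-4-en-1-yl]malonate | BrCC(=O)O[C@@H](CCO[Si](C)(C)C(C)(C)C)/C=C(\C)CCCC(C(=O)OC)C(=O)OC
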